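If X stays in a frozen ratio to Q, a pre-equilibrium, then G and Z grow in a fixed proportion in this closed flask. Q takes L to Z and X takes L to G, so L stands in both rates and cancels, and Q cancels against the frozen ratio.

- Saturday's: Q 2.7 M; E 85 mM (held); run made earlier
- flask: Q 1.9 M; E 85 mM (held); time 15 d

- Saturday's (time / d: G / %, Z / %): 1.25: 0.7, 78.3; 4.00: 0.7, 95.3; 6.00: 0.3, 97.9; 10.0: 1.2, 99.0; 15.0: 0.8, 99.0; 20.0: 0.8, 99.1

(scatter of a reading: 0.3 percentage points)

- at the start none of L is dissolved
- steps under discussion: Q <-> X; Q + L -> Z; L + X -> G; 2 L -> J; Q <-> D; E <-> L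

- share of G in G plus Z at 40 min
- share of G in G plus Z at 15 d
- which of G and Z there is more of at 15 d

Saturday's run reads as a ladder. The first rung is taken to lie before the first reading: at 1.25 d G already reads 0.7% beside Z at 78.3%, a share of 0.886%, with a scatter of 0.3 percentage points on the reading of G. On the next rung, up to 1.25 d, the part of the charge not yet Z reads as halving in 0.567 d on average. Between 4.00 d and 6.00 d it halves more slowly, in 1.72 d, which suggests Q coming back from D. On the last rung, from 10.0 d, Z stays flat near 99.1%.

Summed over Saturday's readings, G over G plus Z is 0.785%. This reads the branching share, a selectivity, and the scatter of that reading is about 0.12 points.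

My own reckoning carries this share to the flask with 1.9 M of Q, since the charge cancels: 0.785% at 15 d, with Z ahead. It gives the same share at 40 min, which is early; no reading stands there, so the freeze is assumed. The forecast gives 0.8% at 40 min and 0.8% at 15 d, with Z ahead: “This ratio is first order in both branches, so it is independent of Q and L”.

The flask gives 0.619% at 40 min and 0.620% at 15 d, with Z ahead at 99.4% against 0.620% for G.

    Q ⇌ X (K = 0.0170, k = 4.10 × 10⁻⁴ /s)
    Q + L → Z (k = 3.00 × 10⁻⁴ /M/s)
    L + X → G (k = 1.10 × 10⁻⁴ /M/s)
    2 L → J (k = 9.40 × 10⁻⁴ /M/s)
    Q ⇌ D (K = 0.560, k = 4.60 × 10⁻⁶ /s)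
    E ⇌ L, rate k6*(csat - [L]) (kL = 0.00160 /s)

The branching share was carried as one number, the reading 0.785% with its scatter of 0.12 points, to both times in this flask, and this flask holds one share at both. A neighbouring flask with 0.76 M of Q gives 0.619% at 40 min and 0.620% at 15 d, again one share, from a smaller charge. The falling back of X to Q is the main reason the share is so small: with that step taken away, this flask's share at 15 d goes from 0.620% to 96.2%.

The readings are simulated on assumed constants; scatter was added.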